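**Retrosynthetic overview**

1. The strategy rests on the cis C2–C3 pair of the dihydrofuran ring. C2 (bonded to O1 and to the enal α-carbon) and the benzylic carbinol C3 are the donor and acceptor carbons of an aldol, and the enal α-carbon is the former ketone carbon of an aryloxyacetone.
2. Target ⇒ 2-(3-hydroxyprop-1-en-2-yl) compound (allylic oxidation of the isopropenyl CH3) ⇒ 2-isopropenyl C3 isovalerate ⇒ C3 alcohol ⇒ (ketone methylenation) cis-2-acetyl-3-silyloxy compound.
3. Key disconnection C2–C3: the cis-2-acetyl-2,3-dihydrobenzofuran-3-ol ⇒ 5-[(1S)-1-acetoxyethyl]-2-(2-oxopropoxy)benzaldehyde by an L-proline enamine 5-enolexo aldol. The dihydrofuran ring is the only ring formed, on the purchased benzene ring.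
4. Keto aldehyde ⇒ methallyl ether (ozonolysis) ⇒ aryl bromide (Br/Li exchange, DMF) ⇒ 3'-bromo-4'-hydroxyacetophenone, with the side-chain (S)-carbinol set by asymmetric transfer hydrogenation after the phenol is alkylated.

Key step: step 6

Remark on the chemistry: the sense of induction in step 6 (L-proline giving 2S,3R) is assigned from the Houk–List enamine model by analogy with the L-proline aldol of hydroxyacetone, and is taken as the working assumption.

**Route**

Step 1
Reactants: 1 1-(3-bromo-4-hydroxyphenyl)ethanone; 2 3-chloro-2-methylprop-1-ene (methallyl chloride)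
Product: 3 1-[3-bromo-4-(2-methylprop-2-enyloxy)phenyl]ethanone
Conditions: K2CO3, NaI (cat.), DMF, 60 °C
Reagents that add atoms: none
Why: Williamson ether synthesis, in which the acidified phenoxide displaces the primary allylic chloride by SN2 under iodide catalysis; alkylating the phenol before the carbinol exists removes any later para-quinone-methide pathway to racemisation.

Step 2
Reactants: 3 1-[3-bromo-4-(2-methylprop-2-enyloxy)phenyl]ethanone
Product: 4 (1S)-1-[3-bromo-4-(2-methylprop-2-enyloxy)phenyl]ethanol
Conditions: RuCl[(S,S)-TsDPEN](p-cymene) (cat.), HCO2H/Et3N (5:2), 30 °C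
Reagents that add atoms: none
Why: Noyori–Ikariya asymmetric transfer hydrogenation, in which the (S,S)-TsDPEN ruthenium hydride delivers hydride and proton through the six-membered outer-sphere transition state to the Re face of the aryl methyl ketone, setting the (S)-carbinol while the alkene and the aryl bromide are left alone.

Step 3
Reactants: 4 (1S)-1-[3-bromo-4-(2-methylprop-2-enyloxy)phenyl]ethanol
Product: 7 5-[(1S)-1-hydroxyethyl]-2-(2-methylprop-2-enyloxy)benzaldehyde, via dilithiated aryl alkoxide 5 (not isolated), via lithium hemiaminal alkoxide 6 (not isolated)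
Conditions: n-BuLi (2.2 equiv), THF, −78 °C; then DMF, −78 to 0 °C; aq. NH4Cl
Reagents that add atoms: N,N-dimethylformamide, CN(C)C=O
Why: Bromine–lithium exchange followed by Bouveault formylation: the first equivalent of n-BuLi makes the lithium alkoxide, the second exchanges the aryl bromide faster than any deprotonation at −78 °C, and the aryllithium adds to DMF to give a hemiaminal alkoxide that releases the aldehyde only on work-up, the carbinol centre being untouched.

Step 4
Reactants: 7 5-[(1S)-1-hydroxyethyl]-2-(2-methylprop-2-enyloxy)benzaldehyde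
Product: 8 (1S)-1-[3-formyl-4-(2-methylprop-2-enyloxy)phenyl]ethyl acetate
Conditions: Ac2O, pyridine, DMAP (cat.), CH2Cl2, 0 °C to rt
Reagents that add atoms: acetic anhydride, CC(=O)OC(C)=O
Why: DMAP-catalysed acyl transfer to the secondary alcohol, which takes place at oxygen with retention and leaves the aldehyde and the alkene alone.

Step 5
Reactants: 8 (1S)-1-[3-formyl-4-(2-methylprop-2-enyloxy)phenyl]ethyl acetate
Product: 10 5-[(1S)-1-acetoxyethyl]-2-(2-oxopropoxy)benzaldehyde, via secondary ozonide 9 (not isolated)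
Conditions: O3, CH2Cl2, −78 °C (to first faint blue); then Me2S, −78 °C to rt
Reagents that add atoms: ozone, [O-][O+]=O
Why: Criegee ozonolysis with reductive work-up cleaves the electron-rich 1,1-disubstituted alkene much faster than the formyl-deactivated arene, so the ketone is unveiled under neutral conditions and the base-induced aldol condensation to a 2-acetylbenzofuran, typical of salicylaldehyde alkylation with chloroacetone, is avoided.

Step 6
Reactants: 10 5-[(1S)-1-acetoxyethyl]-2-(2-oxopropoxy)benzaldehyde
Product: 13 (1S)-1-[(2S,3R)-2-acetyl-3-hydroxy-2,3-dihydro-1-benzofuran-5-yl]ethyl acetate, via proline enamine 11 (not isolated), via iminium carboxylate 12 (not isolated)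
Conditions: L-proline (30 mol%), DMF, 0–4 °C
Reagents that add atoms: none
Why: L-Proline condenses with the ketone of 10 to give the (E)-enamine 11 on the aryloxy-bearing carbon; this carbon adds to the ortho formyl group, which is activated by a hydrogen bond from the carboxylic acid, and the iminium carboxylate 12 is hydrolysed to 13 with release of the catalyst. The closest known reaction is the proline-catalysed intramolecular enolexo aldolisation of ortho-(2-oxoalkoxy)aryl carbonyl compounds to cis-2-acyl-2,3-dihydrobenzofuran-3-ols. The dihydrofuran ring closes in a 5-(enolexo)-exo-trig mode by forming C2–C3. C2 should be set (S) by catalyst control, since the anti (E)-enamine of L-proline is attacked on the face syn to the carboxylic acid as in the Houk–List model, and C3 should be set (R) because the compact hydrogen-bonded five-ring transition state keeps the iminium carbon and the aldehyde oxygen on the same side, which gives the cis aldol kinetically. The step needs reaction at the oxygen-bearing α-carbon and not at the methyl group (whose enamine could only close a seven-membered ring), cyclisation in preference to intermolecular aldol (the arene holds donor and acceptor on adjacent carbons), and survival of the β-hydroxy ketone, which is why it is run cold without added acid or base and the product is silylated at once. The remote (S)-acetate is a spectator, so any (2R,3S) product would be a diastereomer and not an enantiomer of 13.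

Step 7
Reactants: 13 (1S)-1-[(2S,3R)-2-acetyl-3-hydroxy-2,3-dihydro-1-benzofuran-5-yl]ethyl acetate
Product: 14 (1S)-1-[(2S,3R)-2-acetyl-3-(tert-butyldimethylsilyloxy)-2,3-dihydro-1-benzofuran-5-yl]ethyl acetate
Conditions: TBSOTf, 2,6-lutidine, CH2Cl2, −78 °C
Reagents that add atoms: tert-butyldimethylsilyl trifluoromethanesulfonate, CC(C)(C)[Si](C)(C)OS(=O)(=O)C(F)(F)F
Why: Silylation with a silyl triflate and a hindered pyridine base at −78 °C is faster than enolisation, so the β-hydroxy ketone is capped without retro-aldol, C2 epimerisation or E1cB loss of water, and no stereocentre is touched.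

Step 8
Reactants: 14 (1S)-1-[(2S,3R)-2-acetyl-3-(tert-butyldimethylsilyloxy)-2,3-dihydro-1-benzofuran-5-yl]ethyl acetate
Product: 15 (1S)-1-[(2R,3R)-3-(tert-butyldimethylsilyloxy)-2-(prop-1-en-2-yl)-2,3-dihydro-1-benzofuran-5-yl]ethyl acetate
Conditions: Zn, CH2Br2, TiCl4 (reagent pre-formed in THF, 0–5 °C), CH2Cl2, 0 °C to rt
Reagents that add atoms: dibromomethane, BrCBr
Why: Takai–Lombardo methylenation, in which the non-basic zinc/titanium methylene reagent converts the ketone into the 1,1-disubstituted alkene without enolisation, so C2 is not epimerised, the β-silyloxy group is not eliminated and the acetate is not attacked (the C2 descriptor changes to R only through the priority change).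

Step 9
Reactants: 15 (1S)-1-[(2R,3R)-3-(tert-butyldimethylsilyloxy)-2-(prop-1-en-2-yl)-2,3-dihydro-1-benzofuran-5-yl]ethyl acetate
Product: 16 (1S)-1-[(2R,3R)-3-hydroxy-2-(prop-1-en-2-yl)-2,3-dihydro-1-benzofuran-5-yl]ethyl acetate
Conditions: Bu4NF, AcOH, THF, 0 °C to rt
Reagents that add atoms: none
Why: Fluoride-induced Si–O cleavage driven by the Si–F bond, buffered with acetic acid so that the acetate is neither cleaved nor migrated; with the ketone gone the free alcohol has no E1cB path to a benzofuran.

Step 10
Reactants: 16 (1S)-1-[(2R,3R)-3-hydroxy-2-(prop-1-en-2-yl)-2,3-dihydro-1-benzofuran-5-yl]ethyl acetate; 17 3-methylbutanoic anhydride (isovaleric anhydride)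
Product: 18 (2R,3R)-5-[(1S)-1-acetoxyethyl]-2-(prop-1-en-2-yl)-2,3-dihydro-1-benzofuran-3-yl 3-methylbutanoate
Conditions: DMAP (cat.), Et3N, CH2Cl2, 0 °C
Reagents that add atoms: none
Why: DMAP-catalysed acylation of the secondary benzylic alcohol by the anhydride at low temperature, with retention at C3 because only the O–H bond is broken.

Step 11
Reactants: 18 (2R,3R)-5-[(1S)-1-acetoxyethyl]-2-(prop-1-en-2-yl)-2,3-dihydro-1-benzofuran-3-yl 3-methylbutanoate
Product: 19 (2R,3R)-5-[(1S)-1-acetoxyethyl]-2-(3-hydroxyprop-1-en-2-yl)-2,3-dihydro-1-benzofuran-3-yl 3-methylbutanoate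
Conditions: SeO2 (0.5 equiv), t-BuOOH, CH2Cl2, rt
Reagents that add atoms: selenium dioxide, O=[Se]=O (delivers the oxygen); tert-butyl hydroperoxide, CC(C)(C)OO (terminal oxidant that restores it)
Why: Sharpless-type catalytic SeO2 allylic oxidation (ene reaction, then [2,3]-sigmatropic shift), in which the methyl group of a 1,1-disubstituted alkene reacts in preference to the methine; C2–H is further deactivated by O1 on the same carbon and the acyloxy carbon next to it, so CH3 should become CH2OH with the double bond back in place.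

Step 12
Reactants: 19 (2R,3R)-5-[(1S)-1-acetoxyethyl]-2-(3-hydroxyprop-1-en-2-yl)-2,3-dihydro-1-benzofuran-3-yl 3-methylbutanoate
Product: 20 (2R,3R)-5-[(1S)-1-acetoxyethyl]-2-(3-oxoprop-1-en-2-yl)-2,3-dihydro-1-benzofuran-3-yl 3-methylbutanoate (CNP0252902.1)
Conditions: MnO2, CH2Cl2, rt
Reagents that add atoms: none
Why: MnO2 oxidation of the primary allylic alcohol, heterogeneous and neutral, should give the α-substituted acrolein without touching the two esters or any of the three stereocentres.

**Compound list**

1 | 1-(3-bromo-4-hydroxyphenyl)ethanone (3'-bromo-4'-hydroxyacetophenone) | CC(=O)c1ccc(O)c(Br)c1 | starting material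
2 | 3-chloro-2-methylprop-1-ene (methallyl chloride) | CC(=C)CCl | starting material
3 | 1-[3-bromo-4-(2-methylprop-2-enyloxy)phenyl]ethanone | CC(=C)COc1ccc(cc1Br)C(C)=O | intermediate
4 | (1S)-1-[3-bromo-4-(2-methylprop-2-enyloxy)phenyl]ethanol | CC(=C)COc1ccc(cc1Br)[C@H](C)O | intermediate
5 | lithium (1S)-1-[3-lithio-4-(2-methylprop-2-enyloxy)phenyl]ethoxide | CC(=C)COc1ccc(cc1[Li])[C@H](C)O[Li] | intermediate (not isolated)
6 | dilithium salt of the DMF adduct, aryl-CH(OLi)NMe2 with the side-chain lithium alkoxide (hemiaminal carbon unassigned) | CC(=C)COc1ccc(cc1C(O[Li])N(C)C)[C@H](C)O[Li] | intermediate (not isolated)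
7 | 5-[(1S)-1-hydroxyethyl]-2-(2-methylprop-2-enyloxy)benzaldehyde | CC(=C)COc1ccc(cc1C=O)[C@H](C)O | intermediate
8 | (1S)-1-[3-formyl-4-(2-methylprop-2-enyloxy)phenyl]ethyl acetate | CC(=C)COc1ccc(cc1C=O)[C@H](C)OC(C)=O | intermediate
9 | (1S)-1-{3-formyl-4-[(3-methyl-1,2,4-trioxolan-3-yl)methoxy]phenyl}ethyl acetate (trioxolane carbon unassigned) | CC1(COc2ccc(cc2C=O)[C@H](C)OC(C)=O)OCOO1 | intermediate (not isolated)
10 | 5-[(1S)-1-acetoxyethyl]-2-(2-oxopropoxy)benzaldehyde | CC(=O)COc1ccc(cc1C=O)[C@H](C)OC(C)=O | intermediate (key-step precursor)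
11 | (2S)-1-[(E)-1-{4-[(1S)-1-acetoxyethyl]-2-formylphenoxy}prop-1-en-2-yl]pyrrolidine-2-carboxylic acid | C/C(=C\Oc1ccc(cc1C=O)[C@H](C)OC(C)=O)N1CCC[C@H]1C(O)=O | intermediate (not isolated)
12 | iminium carboxylate of 13 with L-proline (zwitterion) | CC(=[N+]3CCC[C@H]3C([O-])=O)[C@H]1Oc2ccc([C@H](C)OC(C)=O)cc2[C@H]1O | intermediate (not isolated)
13 | (1S)-1-[(2S,3R)-2-acetyl-3-hydroxy-2,3-dihydro-1-benzofuran-5-yl]ethyl acetate | CC(=O)[C@H]1Oc2ccc([C@H](C)OC(C)=O)cc2[C@H]1O | intermediate (key-step product)
14 | (1S)-1-[(2S,3R)-2-acetyl-3-(tert-butyldimethylsilyloxy)-2,3-dihydro-1-benzofuran-5-yl]ethyl acetate | CC(=O)[C@H]1Oc2ccc([C@H](C)OC(C)=O)cc2[C@H]1O[Si](C)(C)C(C)(C)C | intermediate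
15 | (1S)-1-[(2R,3R)-3-(tert-butyldimethylsilyloxy)-2-(prop-1-en-2-yl)-2,3-dihydro-1-benzofuran-5-yl]ethyl acetate | CC(=C)[C@H]1Oc2ccc([C@H](C)OC(C)=O)cc2[C@H]1O[Si](C)(C)C(C)(C)C | intermediate
16 | (1S)-1-[(2R,3R)-3-hydroxy-2-(prop-1-en-2-yl)-2,3-dihydro-1-benzofuran-5-yl]ethyl acetate | CC(=C)[C@H]1Oc2ccc([C@H](C)OC(C)=O)cc2[C@H]1O | intermediate
17 | 3-methylbutanoic anhydride (isovaleric anhydride) | CC(C)CC(=O)OC(=O)CC(C)C | starting material
18 | (2R,3R)-5-[(1S)-1-acetoxyethyl]-2-(prop-1-en-2-yl)-2,3-dihydro-1-benzofuran-3-yl 3-methylbutanoate | CC(=C)[C@H]1Oc2ccc([C@H](C)OC(C)=O)cc2[C@H]1OC(=O)CC(C)C | intermediate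
19 | (2R,3R)-5-[(1S)-1-acetoxyethyl]-2-(3-hydroxyprop-1-en-2-yl)-2,3-dihydro-1-benzofuran-3-yl 3-methylbutanoate | C=C(CO)[C@H]1Oc2ccc([C@H](C)OC(C)=O)cc2[C@H]1OC(=O)CC(C)C | intermediate
20 | (2R,3R)-5-[(1S)-1-acetoxyethyl]-2-(3-oxoprop-1-en-2-yl)-2,3-dihydro-1-benzofuran-3-yl 3-methylbutanoate | C=C(C=O)[C@H]1Oc2ccc([C@H](C)OC(C)=O)cc2[C@H]1OC(=O)CC(C)C | target

**Step count**

Total: 12 steps. Longest linear sequence: 12 steps (1 to 20).

**Steps most likely to fail, with fallbacks**

Step 6. What may go wrong is insufficient face discrimination at the enamine, which would give the ring-diastereomeric cis aldol alongside 13, together with loss of material by dehydration to the aromatic 2-acetylbenzofuran. The fallback sets out from 10 and comes back at 16; the ring configuration is then secured by enzymatic kinetic resolution and no longer by the cyclisation catalyst. The closure of 10 is run as in step 6 (or with pyrrolidine/AcOH, which keeps the cis preference without chiral bias), and 13 is carried on together with its ring diastereomer (1S)-1-[(2R,3S)-2-acetyl-3-hydroxy-2,3-dihydro-1-benzofuran-5-yl]ethyl acetate F1. The mixture is silylated as in step 7, giving (1S)-1-[(2R,3S)-2-acetyl-3-(tert-butyldimethylsilyloxy)-2,3-dihydro-1-benzofuran-5-yl]ethyl acetate F2 beside 14. Methylenation as in step 8 gives (1S)-1-[(2S,3S)-3-(tert-butyldimethylsilyloxy)-2-(prop-1-en-2-yl)-2,3-dihydro-1-benzofuran-5-yl]ethyl acetate F3 beside 15, and desilylation as in step 9 gives (1S)-1-[(2S,3S)-3-hydroxy-2-(prop-1-en-2-yl)-2,3-dihydro-1-benzofuran-5-yl]ethyl acetate F4 beside 16. The alcohol mixture is treated with Burkholderia cepacia lipase (or Candida antarctica lipase B) and vinyl acetate in MTBE at 30 °C. By Kazlauskas' rule, with the fused arene as the large group, the 3S alcohol should be acetylated to (2S,3S)-5-[(1S)-1-acetoxyethyl]-2-(prop-1-en-2-yl)-2,3-dihydro-1-benzofuran-3-yl acetate F5, while the 3R alcohol 16 should stay unreacted. It is separated by chromatography and enters step 10.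

Step 8. What may go wrong is β-elimination of the silyloxy group (aromatisation) or C2 epimerisation promoted by the Lewis-acidic zinc and titanium halides, or sluggish reaction of the hindered, doubly oxygen-flanked ketone. The fallback sets out from 14 and comes back at 16, replacing direct methylenation by a Peterson olefination. Me3SiCH2MgCl pre-mixed with anhydrous CeCl3 (THF, −78 °C) is non-basic and should add to the ketone faster than to the acetate, giving the tertiary β-hydroxysilane (1S)-1-[(2S,3R)-3-(tert-butyldimethylsilyloxy)-2-[2-hydroxy-1-(trimethylsilyl)propan-2-yl]-2,3-dihydro-1-benzofuran-5-yl]ethyl acetate F6 as a mixture at the new carbinol. Aqueous HF in MeCN (0 °C to rt) should then bring about the acid-type Peterson elimination to the 1,1-disubstituted alkene and remove the silyl ether in the same flask, giving 16.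

Step 11. What may go wrong is competing ene attack at C2–H, over-oxidation, or acid-promoted loss of the C3 ester with aromatisation under the selenium conditions. The fallback sets out from 18 and comes back at 20, going through a halide and not through the alcohol 19. Ene-type allylic chlorination with hypochlorous acid generated from Ca(OCl)2 and CO2 (CH2Cl2/H2O, 0 °C), a reaction typical of isopropenyl groups, should give (2R,3R)-5-[(1S)-1-acetoxyethyl]-2-(3-chloroprop-1-en-2-yl)-2,3-dihydro-1-benzofuran-3-yl 3-methylbutanoate F7. Amine N-oxide oxidation of the allylic chloride (N-methylmorpholine N-oxide, NaI cat., MeCN, rt; Ganem-type) should then give the enal 20 directly.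

**Further compounds**

F1 | step 6 | (1S)-1-[(2R,3S)-2-acetyl-3-hydroxy-2,3-dihydro-1-benzofuran-5-yl]ethyl acetate | CC(=O)[C@@H]1Oc2ccc([C@H](C)OC(C)=O)cc2[C@@H]1O
F2 | step 6 | (1S)-1-[(2R,3S)-2-acetyl-3-(tert-butyldimethylsilyloxy)-2,3-dihydro-1-benzofuran-5-yl]ethyl acetate | CC(=O)[C@@H]1Oc2ccc([C@H](C)OC(C)=O)cc2[C@@H]1O[Si](C)(C)C(C)(C)C
F3 | step 6 | (1S)-1-[(2S,3S)-3-(tert-butyldimethylsilyloxy)-2-(prop-1-en-2-yl)-2,3-dihydro-1-benzofuran-5-yl]ethyl acetate | CC(=C)[C@@H]1Oc2ccc([C@H](C)OC(C)=O)cc2[C@@H]1O[Si](C)(C)C(C)(C)C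
F4 | step 6 | (1S)-1-[(2S,3S)-3-hydroxy-2-(prop-1-en-2-yl)-2,3-dihydro-1-benzofuran-5-yl]ethyl acetate | CC(=C)[C@@H]1Oc2ccc([C@H](C)OC(C)=O)cc2[C@@H]1O
F5 | step 6 | (2S,3S)-5-[(1S)-1-acetoxyethyl]-2-(prop-1-en-2-yl)-2,3-dihydro-1-benzofuran-3-yl acetate | CC(=C)[C@@H]1Oc2ccc([C@H](C)OC(C)=O)cc2[C@@H]1OC(C)=O
F6 | step 8 | (1S)-1-[(2S,3R)-3-(tert-butyldimethylsilyloxy)-2-[2-hydroxy-1-(trimethylsilyl)propan-2-yl]-2,3-dihydro-1-benzofuran-5-yl]ethyl acetate | CC(O)(C[Si](C)(C)C)[C@H]1Oc2ccc([C@H](C)OC(C)=O)cc2[C@H]1O[Si](C)(C)C(C)(C)C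
F7 | step 11 | (2R,3R)-5-[(1S)-1-acetoxyethyl]-2-(3-chloroprop-1-en-2-yl)-2,3-dihydro-1-benzofuran-3-yl 3-methylbutanoate | C=C(CCl)[C@H]1Oc2ccc([C@H](C)OC(C)=O)cc2[C@H]1OC(=O)CC(C)C
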